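The runs were computed for substances that don't exist; scatter was added.

**The books.** Molar per minute is the unit of these books, which follow the solid reagent, entry by entry, through the flasks below.

| setting | north-east | north | epsilon | gamma | delta | zeta |
|---|---|---|---|---|---|---|
| left-handed substrate | 0.031 M | 0.048 M | 0.022 M | 0.022 M | 0.022 M | 0.022 M |
| right-handed substrate | 0.031 M | 0.048 M | 0.022 M | 0.022 M | 0.022 M | 0.022 M |
| solid reagent | 1.1 equiv | 1.1 equiv | 1.10 equiv | 1.10 equiv | 1.10 equiv | 1.10 equiv |
| free catalyst | 0.5 mol% | 0.5 mol% | 0.5 mol% | 0.5 mol% | 0.5 mol% | 0.5 mol% |
| temperature | 12 °C | 40 °C |  | 25 °C | 50 °C | 0 °C |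
| remark | run made earlier | run made earlier | at 50 °C until 5.0 min, from then on at 0 °C |  |  |  |
| time |  |  | 10 min | 10 min | 10 min | 10 min |

- north-east (time / min: left-handed product / %, right-handed product / %, left-handed substrate / %): 1.33: 0.8, 1.0, 49.2; 4.00: 3.1, 2.8, 45.9; 6.00: 5.6, 3.0, 43.5; 10.0: 9.4, 4.5, 40.8; 15.0: 15.1, 7.2, 33.8; 20.0: 19.1, 11.1, 30.4; 25.0: 24.3, 14.1, 26.0
- north (time / min: left-handed product / %, right-handed product / %, left-handed substrate / %): 0.333: 0, 0.3, 50.0; 1.00: 0.5, 0.5, 49.2; 1.33: 0.8, 0.3, 48.8; 2.50: 1.8, 0.5, 48.9; 4.00: 2.6, 0.3, 47.2; 5.00: 4.4, 2.3, 46.3; 6.00: 4.1, 2.1, 45.9

(each reading ± 0.5 percentage points)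

- free catalyst is single-handed; left-handed substrate and right-handed substrate are mirror images of each other, charged as a racemate, each of them at the stated concentration
- as a solid, counted per litre of solution: solid reagent
- on the list of suspects stand: coupling partner + free catalyst + left-handed substrate -> free catalyst + left-handed product; coupling partner + free catalyst + right-handed substrate -> free catalyst + right-handed product; coupling partner + free catalyst -> spent catalyst; solid reagent <-> coupling partner
- at the start none of the solid reagent is in solution

- the best flask by share of left-handed product in all that became left-handed product or right-handed product; "all alike" if 1.5 percentage points covers them all (epsilon / gamma / delta / zeta / all alike)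
- share of left-handed product in all that became left-handed product or right-handed product, epsilon
- share of left-handed product in all that became left-handed product or right-handed product, gamma
- share of left-handed product in all that became left-handed product or right-handed product, delta
- share of left-handed product in all that became left-handed product or right-handed product, zeta

**The charge.** Each of epsilon, gamma, delta and zeta charges 0.0242 M of solid reagent against 0.0440 M of the two substrates together, so the solid reagent is the limiting reagent, and product has a ceiling of 55.0 % of both substrates. Catalyst death is a small entry: losing the whole free catalyst costs 0.455 % of the solid reagent.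

**The feed.** In the north-east run, at 12 °C, the products read 24.3 % and 14.1 % at 25.0 min, which gives 9.52 × 10⁻⁴ M min⁻¹; this feed rate, the product made per litre and minute on average up to that reading, is what the books carry. The north run, at 40 °C and with more substrate, gives 9.92 × 10⁻⁴ M min⁻¹ at 6.00 min, and with the feed so alike the readings point to the dissolving of solid reagent as the rate-limiting step.

**The reckoning.** At this feed, held constant, the reckoning puts 39.4 % of the solid reagent dissolved after 10 min in each of the four asked flasks and, counting all of that as product, 21.6 % of both substrates converted; by the same reckoning the solid reagent lasts 25.4 min. The two hands divide that amount. The north-east share reads 63.3 % and the north share 66.1 %, but the north right-handed product reads 2.1 % with a scatter of 0.5 percentage points, so this reckoning names no trend with temperature.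

**The forecast.** The forecast gives all alike, with 66.7 % for epsilon, 66.5 % for gamma, 67 % for delta and 66 % for zeta, holding that “selectivity is essentially temperature-independent”.

**The result.** The highest share stands in zeta at 67.2 %; epsilon gives 63.9 %, gamma 63.9 % and delta 61.2 %.

    coupling partner + free catalyst + left-handed substrate → free catalyst + left-handed product (k = 23100 L² mol⁻² s⁻¹, Ea = 26.0 kJ mol⁻¹)
    coupling partner + free catalyst + right-handed substrate → free catalyst + right-handed product (k = 13800 L² mol⁻² s⁻¹, Ea = 30.0 kJ mol⁻¹)
    coupling partner + free catalyst → spent catalyst (k = 4.36 L mol⁻¹ min⁻¹, Ea = 50.0 kJ mol⁻¹)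
    solid reagent ⇌ coupling partner, rate k4*(cs4 - [coupling partner]) while solid is left; crystals form when [coupling partner] > cs4 (solubility = 8.30 mM, k = 0.123 min⁻¹)
    (constants at 50 °C)

**Same ledger.** At 10.0 min epsilon keeps 60.8 % of its solid reagent, where the feed reckoned 60.6 %. The neighbouring flask is epsilon read at 40 min, past the reckoned 25.4 min of supply, so the feed puts its products at the ceiling of 55.0 %. That neighbouring flask holds 0 % solid reagent, 34.1 % left-handed product and 20.9 % right-handed product, a share of 62.0 %.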